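A closed, stirred vessel at constant temperature and volume holds substrate, partner, free catalyst and impurity; the four flasks share their [partner], [free catalyst] and [impurity] and differ in [substrate].

| flask | substrate | partner | free catalyst | impurity | remark | time |
|---|---|---|---|---|---|---|
| delta | 0.14 M | 0.175 M | 2.5 mM | 2.2 mM | run made earlier |  |
| beta | 1.3 M | 0.175 M | 2.5 mM | 2.2 mM | run made earlier |  |
| north-west | 0.25 M | 0.175 M | 2.5 mM | 2.2 mM |  | 2.0 min |
| north | 0.12 M | 0.175 M | 2.5 mM | 2.2 mM |  | 2.0 min |
| west | 1.0 M | 0.175 M | 2.5 mM | 2.2 mM |  | 2.0 min |
| east | 0.50 M | 0.175 M | 2.5 mM | 2.2 mM |  | 2.0 min |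

| run | time / s | product / % |
|---|---|---|
| delta | 10.0 | 7 |
| delta | 15.0 | 11 |
| delta | 25.0 | 20 |
| delta | 40.0 | 29 |
| delta | 50.0 | 34 |
| delta | 60.0 | 39 |
| beta | 10.0 | 1 |
| beta | 15.0 | 0 |
| beta | 25.0 | 3 |
| beta | 40.0 | 3 |
| beta | 50.0 | 2 |
| beta | 60.0 | 6 |

(each reading ± 1.5 percentage points)

* all flasks from highest to lowest amount of product, in percent of the substrate charged, at 2.0 min (north-west / north / west / east)
* the amount of product, in percent of the substrate charged of the flask you put first, at 2.0 min
* the amount of product, in percent of the substrate charged of the flask you put last, at 2.0 min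



Take the main step first. The last delta reading, 39% of 0.14 M, is 54.6 mM of product after 60.0 s. The last beta reading, 6% of 1.3 M, is 78.0 mM, though its scatter is 1.5 percentage points. Ten times the substrate therefore gives a similar concentration of product, which looks like a rate of zero order in substrate. Call the output the [product] made in the asked time at delta's mean rate, whatever the substrate charge: 109 mM. Dividing by the charge gives 10.9% for west and 91.0% for north, and the flask with the smallest charge comes first.

Now add the drawdown of partner, taking one partner per product. Delta's last reading then gives a pseudo-first-order constant of 0.00623 s⁻¹, and the output falls to 92.2 mM, or 76.8% for north.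

Last comes the impurity, 2.2 mM against 2.5 mM of free catalyst. If it competes with substrate for free catalyst, the loss follows [impurity]/[substrate], which is 1.83% in north and 0.220% in west. Delta's slowing may then be partly catalyst loss, and that ratio is smaller in west. This reckoning therefore keeps 10.9% for west and treats 76.8% as the figure for north.

The forecast gives north > north-west > east > west, with 71% (60% to 80%) first and 9% (7.5% to 11%) last, on the ground that “the catalyst is saturated”; it stands lower than this reckoning on north and on west.

The flasks give north > north-west > east > west, with 64.4% in north and 11.6% in west.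

    substrate + free catalyst → catalyst intermediate A (k = 400 M⁻¹ s⁻¹)
    partner + catalyst intermediate A → catalyst intermediate B (k = 10.0 M⁻¹ s⁻¹)
    substrate ⇌ dormant form (K = 1.40, k = 0.0230 s⁻¹)
    catalyst intermediate C → free catalyst + product (k = 1.00 s⁻¹)
    catalyst intermediate B → catalyst intermediate C (k = 2.10 s⁻¹)
    free catalyst + impurity → spent catalyst (k = 250 M⁻¹ s⁻¹)

Against the output of 109 mM, west holds 116 mM of product and north 77.3 mM. At the start free catalyst goes to substrate 730 times as fast as to impurity in west and 87.3 times as fast in north, and at 2.00 min spent catalyst stands at 12.4% in west and 69.9% in north. A neighbour of west with 6.30 mM of free catalyst has its output scaled to 275 mM, more than the partner charge of 175 mM. By 2.00 min that neighbour has made 173 mM, and partner, the limiting reagent there, stands at 0.95% of its charge.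

The runs are calculated from invented constants; noise was put on by code.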